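Assumption: atoms keep the target's locants (decalin C1–C8a with C1 = acyloxy carbon, C3 = ring-methyl carbon, C7 = carbinol, C8 = quaternary carbon; side chain C1'–C12' counted from the free acid), and in step 1 the cinchona pseudoenantiomer that gives the S enone is used.

**Retrosynthetic overview**
1. Calbistrin C ⇒ Stille coupling (C7'–C8') of a stannyl trienoic acid with a decalin ester that carries a vinyl iodide.
2. Key bond: the C1–O acyl bond, made by esterifying the axial C1 alcohol with an anti-aldol iodo acid while C8 is still tertiary; C8 and C7 are then set by an enolate aldol and a chelation-controlled methyl addition.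
3. Decalin alcohol ⇒ linear dienone ⇒ cis-fused, siloxane-bridged tricycle; the C4 ketone that activates the dienophile also serves for C3 methylation and is then removed as C4=C4a.
4. Ring A comes ready-made from cyclohexa-1,3-diene (O2, asymmetric Kornblum–DeLaMare sets C1–O); ring B is closed second by a silyl-acetal-tethered type 2 Diels–Alder that relays C1 to C8a.
5. Side-chain pieces: Negishi carboalumination plus Evans anti-aldol (C10', C11'); hydrostannylation plus Horner–Wadsworth–Emmons.

**Route**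

Step 1
Reactants: 1 cyclohexa-1,3-diene
Product: 3 (S)-4-hydroxycyclohex-2-en-1-one, via endoperoxide 2 (not isolated)
Conditions: O2, tetraphenylporphyrin (cat.), visible light, CH2Cl2, −30 °C; then O-acetyl-6'-demethyl cinchona base (5 mol%), CH2Cl2, rt
Reagents that add atoms: dioxygen O=O
Why: Singlet-oxygen [4+2] cycloaddition gives the meso endoperoxide, and the chiral-base-catalysed enantioselective Kornblum–DeLaMare rearrangement removes one enantiotopic bridgehead hydrogen, setting C1 as S.

Step 2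
Reactants: 4 pent-1-en-3-one, 3 (S)-4-hydroxycyclohex-2-en-1-one
Product: 7 (S)-4-{[(penta-1,3-dien-3-yloxy)di(propan-2-yl)silyl]oxy}cyclohex-2-en-1-one, via lithium dienolate 5 (not isolated), via chlorosilane 6 (not isolated)
Conditions: 4, LiN(iPr)2, THF, −78 °C; cannulate into iPr2SiCl2 (1.2 equiv), −78 → 0 °C; then 3, imidazole, CH2Cl2, 0 °C → rt
Reagents that add atoms: dichlorodi(propan-2-yl)silane CC(C)[Si](Cl)(Cl)C(C)C
Why: Kinetic α'-deprotonation and O-silylation of the enolate, then silylation of the carbinol by the hindered monochlorosilane, gives the unsymmetrical silyl acetal (stepwise silyl ether formation) without touching C1.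

Step 3
Reactants: 7 silyl acetal triene
Product: 8 siloxane-bridged cis-octalone (1S,4aS,8aR)
Conditions: toluene (5 mM), BHT (cat.), silylated sealed tube, 170 °C, 36 h
Reagents that add atoms: none
Why: Proposed new method: a type 2 intramolecular Diels–Alder reaction in which a 2-silyloxy diene is tied by a four-atom C–O–Si–O tether to the γ-carbinol of a cyclohexenone, so that the tether (not sterics, which would favour the anti face) forces the diene onto the alkene face syn to the C1 oxygen through an endo transition state, bonds C8 to C8a (also the electronically matched sense, nucleophilic diene terminus to the enone β-carbon) and gives the cis ring fusion, setting C8a (R) and C4a (S) from C1; the closest known reaction type is the type 2 intramolecular Diels–Alder reaction with disposable silyl acetal tethers on acyclic dienophiles (temporary silicon connection), not yet shown on a ring dienophile as a relay of a ring carbinol stereocentre.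

Step 4
Reactants: 8 siloxane-bridged cis-octalone
Product: 10 3-methyl tricycle (1S,3S,4aS,8aR), via lithium enolate 9 (not isolated)
Conditions: LiN(iPr)2, THF, −78 °C; MeI, −78 → −30 °C
Reagents that add atoms: iodomethane CI
Why: Kinetic enolate alkylation at the less substituted α-carbon C3; the concave α face is blocked by ring B and the siloxane bridge, so methyl enters on the convex β face and sets C3 as S.

Step 5
Reactants: 10 3-methyl tricycle
Product: 11 C4 alcohol (C4 epimers)
Conditions: LiBH4, THF, 0 °C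
Reagents that add atoms: none
Why: Borohydride reduction of the only ketone removes the epimerisable position next to C3; the new C4 centre is inconsequential because it is eliminated in step 7.

Step 6
Reactants: 11 C4 alcohol
Product: 12 C4 mesylate
Conditions: MsCl, Et3N, CH2Cl2, 0 °C
Reagents that add atoms: methanesulfonyl chloride CS(=O)(=O)Cl
Why: Standard sulfonylation of the only free hydroxyl (C1–O is still tied up in the bridge) installs the leaving group for the later elimination.

Step 7
Reactants: 12 C4 mesylate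
Product: 15 dienone alcohol (1S,3S,8aR), via enone mesylate 13 (not isolated), via acetoxysilyl dienone 14 (not isolated)
Conditions: Pd(OAc)2 (1.1 equiv), MeCN, rt; then DBU, 0 °C; then HF·pyridine, THF, 0 °C
Reagents that add atoms: none
Why: Saegusa–Ito oxidation of the bridgehead silyl enol ether gives the C7 enone regiospecifically, the now γ-acidic C4a–H allows vinylogous E1cB loss of mesylate to the linear C4=C4a/C5=C6 dienone, and fluoride frees the C1 hydroxyl; C1, C3 and C8a are untouched.

Step 8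
Reactants: 16 prop-2-yn-1-ol
Product: 18 (E)-3-iodo-2-methylprop-2-en-1-ol, via alkenylalane 17 (not isolated)
Conditions: AlMe3 (3 equiv), Cp2ZrCl2 (0.25 equiv), CH2Cl2, 0 °C → rt; then I2, THF, −30 → 0 °C
Reagents that add atoms: trimethylalumane C[Al](C)C; diiodine II
Why: Negishi zirconium-catalysed syn carboalumination of the alkyne followed by iodinolysis with retention gives the E vinyl iodide.

Step 9
Reactants: 18 (E)-3-iodo-2-methylprop-2-en-1-ol
Product: 19 (E)-3-iodo-2-methylprop-2-enal
Conditions: MnO2, CH2Cl2, rt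
Reagents that add atoms: none
Why: Chemoselective allylic alcohol oxidation with manganese dioxide, without isomerising the alkene.

Step 10
Reactants: 20 (R)-4-benzyl-3-propanoyl-1,3-oxazolidin-2-one, 19 (E)-3-iodo-2-methylprop-2-enal
Product: 22 (R)-4-benzyl-3-[(2S,3R,4E)-3-hydroxy-5-iodo-2,4-dimethylpent-4-enoyl]-1,3-oxazolidin-2-one, via silyl ether 21 (not isolated)
Conditions: MgCl2 (10 mol%), Et3N, Me3SiCl, EtOAc, rt; then CF3CO2H, MeOH
Reagents that add atoms: none
Why: Evans magnesium-halide-catalysed anti-aldol reaction of the chelated Z-enolate with a non-enolisable enal; the (R)-benzyl auxiliary shields one enolate face and gives the 2S,3R anti adduct (C11', C10'), the trimethylsilyl ether being cleaved on work-up.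

Step 11
Reactants: 22 anti-aldol imide
Product: 23 tert-butyldimethylsilyl ether of 22
Conditions: t-BuMe2SiOTf, 2,6-lutidine, CH2Cl2, −78 → 0 °C
Reagents that add atoms: tert-butyldimethylsilyl trifluoromethanesulfonate CC(C)(C)[Si](C)(C)OS(=O)(=O)C(F)(F)F
Why: Silyl triflate protection of the hindered allylic carbinol prevents self-acylation and retro-aldol in the later steps.

Step 12
Reactants: 23 silyl ether imide
Product: 25 (2S,3R,4E)-3-[(tert-butyldimethylsilyl)oxy]-5-iodo-2,4-dimethylpent-4-enoic acid, via peroxy acid 24 (not isolated)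
Conditions: LiOH, H2O2, THF/H2O, 0 °C; then Na2SO3; aq. HCl to pH 3
Reagents that add atoms: hydrogen peroxide OO
Why: Evans auxiliary cleavage, in which lithium hydroperoxide attacks the exocyclic imide carbonyl selectively without epimerising C11' and sulfite reduces the peracid to the acid.

Step 13
Reactants: 25 iodo acid, 15 dienone alcohol
Product: 27 C1 ester (1S,3S,8aR; acyl 2S,3R,4E), via mixed anhydride 26 (not isolated)
Conditions: 25, 2,4,6-Cl3C6H2COCl, Et3N, THF, rt; then 15, DMAP, toluene, rt → 40 °C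
Reagents that add atoms: none
Why: Yamaguchi esterification (acyl transfer from the mixed anhydride through the acylpyridinium) forms the key C1–O acyl bond with retention at C1 and C11'; it is run while C8 is still tertiary so that the axial carbinol is accessible, and with a compact iodo acid instead of the polyene.

Step 14
Reactants: 27 C1 ester, 28 3-[(tert-butyldimethylsilyl)oxy]propanal
Product: 31 diol (1S,3S,7R,8S,8aS), via lithium enolate 29 (not isolated), via aldol adduct 30 (not isolated)
Conditions: LiN(SiMe3)2 (1.05 equiv), THF, −78 °C, 15 min; 28, −78 °C; then MeMgCl/CeCl3 (premixed, 3 equiv), −78 °C; aq. NH4Cl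
Reagents that add atoms: methylmagnesium chloride C[Mg]Cl
Why: Aldol addition of the α'-enolate builds the C8 quaternary centre from the β face (the axial C1 acyloxy group shields the α face), and chelation-controlled 1,2-addition of the organocerium reagent to the C7 ketone (the aldolate chelate holds the side chain in the carbonyl plane, the now axial C8 methyl blocks the α face) puts the C7 methyl cis to the side chain (7R).

Step 15
Reactants: 31 diol
Product: 32 keto alcohol (1S,3S,7R,8R,8aS)
Conditions: Dess–Martin periodinane, NaHCO3, CH2Cl2, 0 °C → rt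
Reagents that add atoms: none
Why: Dess–Martin oxidation converts the only secondary alcohol into the side-chain ketone; the tertiary C7 alcohol, dienes and vinyl iodide are inert under these buffered conditions.

Step 16
Reactants: 32 keto alcohol
Product: 33 triol vinyl iodide
Conditions: HF·pyridine, pyridine, THF, 0 °C → rt
Reagents that add atoms: none
Why: Buffered fluoride desilylation removes both silyl ethers without base, so the tertiary aldol (C7–C8) and the β-hydroxy ketone do not undergo retro-aldol or elimination.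

Step 17
Reactants: 34 (E)-3-methylpent-2-en-4-yn-1-ol
Product: 35 (2E,4E)-3-methyl-5-(tributylstannyl)penta-2,4-dien-1-ol
Conditions: Bu3SnH, PdCl2(PPh3)2 (2 mol%), THF, 0 °C
Reagents that add atoms: tributylstannane CCCC[SnH](CCCC)CCCC
Why: Palladium-catalysed syn hydrostannylation of the terminal alkyne places tin at the terminus and gives the E vinylstannane; the existing E alkene is kept.

Step 18
Reactants: 35 stannyl dienol
Product: 36 (2E,4E)-3-methyl-5-(tributylstannyl)penta-2,4-dienal
Conditions: MnO2, CH2Cl2, rt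
Reagents that add atoms: none
Why: Allylic oxidation with manganese dioxide, which tolerates the vinylstannane.

Step 19
Reactants: 36 stannyl dienal, 37 2-(diethoxyphosphoryl)acetic acid
Product: 38 (2E,4E,6E)-5-methyl-7-(tributylstannyl)hepta-2,4,6-trienoic acid
Conditions: 37, LiN(SiMe3)2 (2.1 equiv), THF, −78 °C; 36, −78 → 0 °C; pH 5 buffer
Reagents that add atoms: none
Why: Horner–Wadsworth–Emmons olefination with the phosphonoacetate dianion gives the E enoic acid directly, so no ester hydrolysis is needed later.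

Step 20
Reactants: 33 triol vinyl iodide, 38 stannyl trienoic acid
Product: 39 calbistrin C
Conditions: Pd2(dba)3 (5 mol%), AsPh3 (20 mol%), N-methylpyrrolidone, rt, dark
Reagents that add atoms: none
Why: Stille cross-coupling joins C7' and C8' with retention of both alkene geometries to give the all-E tetraene acid; free hydroxyls and the carboxylic acid are tolerated.

**Compound list**
1 | cyclohexa-1,3-diene | C1=CC=CCC1 | starting material
2 | 2,3-dioxabicyclo[2.2.2]oct-5-ene (meso endoperoxide) | C1=CC2CCC1OO2 | intermediate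
3 | (S)-4-hydroxycyclohex-2-en-1-one | O[C@H]1CCC(=O)C=C1 | intermediate
4 | pent-1-en-3-one | CCC(=O)C=C | starting material
5 | lithium penta-1,3-dien-3-olate | [Li]OC(=CC)C=C | intermediate
6 | chloro(penta-1,3-dien-3-yloxy)di(propan-2-yl)silane | CC=C(O[Si](Cl)(C(C)C)C(C)C)C=C | intermediate
7 | (S)-4-{[(penta-1,3-dien-3-yloxy)di(propan-2-yl)silyl]oxy}cyclohex-2-en-1-one (enol ether E/Z mixture) | CC=C(O[Si](C(C)C)(C(C)C)O[C@H]1CCC(=O)C=C1)C=C | intermediate
8 | (1S,4aS,8aR) cis-fused 8-methyl-octalin-4-one with C6=C7 silyl enol ether, C1–O and C7–O bridged by Si(iPr)2 (C8 epimers) | O1[C@H]2CCC(=O)[C@H]3CC=C(O[Si]1(C(C)C)C(C)C)C(C)[C@@H]23 | intermediate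
9 | lithium C3=C4 enolate of 8 | O1[C@H]2CC=C(O[Li])[C@H]3CC=C(O[Si]1(C(C)C)C(C)C)C(C)[C@@H]23 | intermediate
10 | (1S,3S,4aS,8aR) 3-methyl derivative of 8 (methyl cis to H4a and H8a) | O1[C@H]2C[C@H](C)C(=O)[C@H]3CC=C(O[Si]1(C(C)C)C(C)C)C(C)[C@@H]23 | intermediate
11 | (1S,3S,4aS,8aS) C4 alcohol of 10 (C4 epimers) | O1[C@H]2C[C@H](C)C(O)[C@H]3CC=C(O[Si]1(C(C)C)C(C)C)C(C)[C@@H]23 | intermediate
12 | C4 methanesulfonate of 11 | O1[C@H]2C[C@H](C)C(OS(C)(=O)=O)[C@H]3CC=C(O[Si]1(C(C)C)C(C)C)C(C)[C@@H]23 | intermediate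
13 | (1S,3S,4aS,8aS) C7 enone (C5=C6) with C4 mesylate and C1–O–Si(iPr)2–OAc | CC(=O)O[Si](C(C)C)(C(C)C)O[C@H]1C[C@H](C)C(OS(C)(=O)=O)[C@H]2C=CC(=O)C(C)[C@H]21 | intermediate
14 | (1S,3S,8aR)-1-{[acetoxydi(propan-2-yl)silyl]oxy}-3,8-dimethyl-2,3,8,8a-tetrahydronaphthalen-7(1H)-one | CC(=O)O[Si](C(C)C)(C(C)C)O[C@H]1C[C@H](C)C=C2C=CC(=O)C(C)[C@H]21 | intermediate
15 | (1S,3S,8aR)-1-hydroxy-3,8-dimethyl-2,3,8,8a-tetrahydronaphthalen-7(1H)-one (C4=C4a, C5=C6 dienone; C8 epimers) | O[C@H]1C[C@H](C)C=C2C=CC(=O)C(C)[C@H]21 | intermediate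
16 | prop-2-yn-1-ol | C#CCO | starting material
17 | dimethyl[(E)-3-(dimethylalumanyloxy)-2-methylprop-1-enyl]alumane | C[Al](C)/C=C(\C)CO[Al](C)C | intermediate
18 | (E)-3-iodo-2-methylprop-2-en-1-ol | OC/C(C)=C/I | intermediate
19 | (E)-3-iodo-2-methylprop-2-enal | O=C/C(C)=C/I | intermediate
20 | (R)-4-benzyl-3-propanoyl-1,3-oxazolidin-2-one | CCC(=O)N1[C@H](Cc2ccccc2)COC1=O | starting material
21 | trimethylsilyl ether of 22 | I/C=C(\C)[C@H](O[Si](C)(C)C)[C@H](C)C(=O)N1[C@H](Cc2ccccc2)COC1=O | intermediate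
22 | (R)-4-benzyl-3-[(2S,3R,4E)-3-hydroxy-5-iodo-2,4-dimethylpent-4-enoyl]-1,3-oxazolidin-2-one | I/C=C(\C)[C@H](O)[C@H](C)C(=O)N1[C@H](Cc2ccccc2)COC1=O | intermediate
23 | tert-butyldimethylsilyl ether of 22 | I/C=C(\C)[C@H](O[Si](C)(C)C(C)(C)C)[C@H](C)C(=O)N1[C@H](Cc2ccccc2)COC1=O | intermediate
24 | (2S,3R,4E)-3-[(tert-butyldimethylsilyl)oxy]-5-iodo-2,4-dimethylpent-4-eneperoxoic acid | I/C=C(\C)[C@H](O[Si](C)(C)C(C)(C)C)[C@H](C)C(=O)OO | intermediate
25 | (2S,3R,4E)-3-[(tert-butyldimethylsilyl)oxy]-5-iodo-2,4-dimethylpent-4-enoic acid | I/C=C(\C)[C@H](O[Si](C)(C)C(C)(C)C)[C@H](C)C(=O)O | intermediate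
26 | mixed anhydride of 25 with 2,4,6-trichlorobenzoic acid | I/C=C(\C)[C@H](O[Si](C)(C)C(C)(C)C)[C@H](C)C(=O)OC(=O)c1c(Cl)cc(Cl)cc1Cl | intermediate
27 | (1S,3S,8aR)-3,8-dimethyl-7-oxo-1,2,3,7,8,8a-hexahydronaphthalen-1-yl ester of 25 (C8 epimers) | I/C=C(\C)[C@H](O[Si](C)(C)C(C)(C)C)[C@H](C)C(=O)O[C@H]1C[C@H](C)C=C2C=CC(=O)C(C)[C@H]21 | intermediate
28 | 3-[(tert-butyldimethylsilyl)oxy]propanal | O=CCCO[Si](C)(C)C(C)(C)C | starting material
29 | lithium C7=C8 enolate of 27 | I/C=C(\C)[C@H](O[Si](C)(C)C(C)(C)C)[C@H](C)C(=O)O[C@H]1C[C@H](C)C=C2C=CC(O[Li])=C(C)[C@H]21 | intermediate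
30 | aldol adduct: 27 with C8 (S) bearing methyl (α) and CH(OH)CH2CH2OSi-t-BuMe2 (β), C7 ketone (carbinol epimers) | I/C=C(\C)[C@H](O[Si](C)(C)C(C)(C)C)[C@H](C)C(=O)O[C@H]1C[C@H](C)C=C2C=CC(=O)[C@](C)(C(O)CCO[Si](C)(C)C(C)(C)C)[C@H]21 | intermediate
31 | (1S,3S,7R,8S,8aS) diol: C7 tertiary alcohol (methyl β, OH α), side-chain secondary carbinol | I/C=C(\C)[C@H](O[Si](C)(C)C(C)(C)C)[C@H](C)C(=O)O[C@H]1C[C@H](C)C=C2C=C[C@@](C)(O)[C@](C)(C(O)CCO[Si](C)(C)C(C)(C)C)[C@H]21 | intermediate
32 | (1S,3S,7R,8R,8aS) keto alcohol: 8-[3-(silyloxy)propanoyl], C10' silyl ether | I/C=C(\C)[C@H](O[Si](C)(C)C(C)(C)C)[C@H](C)C(=O)O[C@H]1C[C@H](C)C=C2C=C[C@@](C)(O)[C@](C)(C(=O)CCO[Si](C)(C)C(C)(C)C)[C@H]21 | intermediate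
33 | (1S,3S,7R,8R,8aS)-7-hydroxy-8-(3-hydroxypropanoyl)-3,7,8-trimethyl-1,2,3,7,8,8a-hexahydronaphthalen-1-yl (2S,3R,4E)-3-hydroxy-5-iodo-2,4-dimethylpent-4-enoate | I/C=C(\C)[C@H](O)[C@H](C)C(=O)O[C@H]1C[C@H](C)C=C2C=C[C@@](C)(O)[C@](C)(C(=O)CCO)[C@H]21 | intermediate
34 | (E)-3-methylpent-2-en-4-yn-1-ol | C#C/C(C)=C/CO | starting material
35 | (2E,4E)-3-methyl-5-(tributylstannyl)penta-2,4-dien-1-ol | CCCC[Sn](CCCC)(CCCC)/C=C/C(C)=C/CO | intermediate
36 | (2E,4E)-3-methyl-5-(tributylstannyl)penta-2,4-dienal | CCCC[Sn](CCCC)(CCCC)/C=C/C(C)=C/C=O | intermediate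
37 | 2-(diethoxyphosphoryl)acetic acid | CCOP(=O)(CC(=O)O)OCC | starting material
38 | (2E,4E,6E)-5-methyl-7-(tributylstannyl)hepta-2,4,6-trienoic acid | CCCC[Sn](CCCC)(CCCC)/C=C/C(C)=C/C=C/C(=O)O | intermediate
39 | calbistrin C | CC(/C=C/C=C(\C)[C@H](O)[C@H](C)C(=O)O[C@H]1C[C@H](C)C=C2C=C[C@@](C)(O)[C@](C)(C(=O)CCO)[C@H]21)=C\C=C\C(=O)O | target

**Totals**
Total steps: 20. Longest linear sequence: 12 (steps 1–7, 13–16, 20).

**Steps most likely to fail**

Step 3 (the proposed tethered type 2 Diels–Alder). The bridged transition state may be too strained, or the silyl acetal may not survive 170 °C. The fallback uses known chemistry only and sets out from endoperoxide 2. The pseudoenantiomeric cinchona base gives (R)-4-hydroxycyclohex-2-en-1-one F1, which is silylated (t-BuMe2SiCl, imidazole) to silyl ether F2. An ordinary intermolecular Diels–Alder reaction with 3-(tert-butyldimethylsilyloxy)penta-1,3-diene F3 (from 4, t-BuMe2SiOTf, Et3N) adds anti to the C1 silyloxy group with the same regiochemistry and gives cis-octalone F4, which has C4a and C8a as in 8 but C1 epimeric. The main-route operations then follow: LiN(iPr)2/MeI to methyl ketone F5, LiBH4 to alcohol F6, MsCl to mesylate F7, Pd(OAc)2 then DBU to dienone silyl ether F8, and HF·pyridine to 1-epi alcohol F9. Mitsunobu inversion with 4-nitrobenzoic acid (PPh3, DIAD) gives the inverted 4-nitrobenzoate F10, and K2CO3/MeOH returns to the route at 15. The weak point of this fallback is the SN2 inversion at the hindered C1.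

Step 14 (one-pot aldol and methyl addition on the ester). The enolate may attack the neighbouring C1 ester (O-to-C acyl transfer), the aldolate may revert, or the methyl may add on the wrong face of C7. The fallback sets out from 15 and moves this chemistry ahead of the esterification. Et3SiOTf/2,6-lutidine gives triethylsilyl ether F11. The aldol from its LiN(iPr)2 enolate and 28 is isolated as β-hydroxy ketone F12; there is no ester in the molecule at this point. Methyl is added through the titanium aldolate chelate with MeTi(OiPr)3 (Reetz-type chelation control) to give diol F13, and Dess–Martin oxidation gives keto alcohol F14. Removal of only the triethylsilyl group (HF·pyridine/pyridine, 0 °C) gives C1 alcohol F15, which is esterified with 25 through mixed anhydride 26 (Yamaguchi, 60 °C), returning to the route at 32. The price is a harder acylation next to the quaternary C8.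

Step 7 (Saegusa, elimination and desilylation in one flask). The bridgehead silyl enol ether may oxidise sluggishly, or the mesylate may be lost before the enone is formed. The fallback sets out from 10 and removes the C4 oxygen through an enol triflate instead. Pd(OAc)2 then HF·pyridine applied directly to 10 gives ene-dione F16, a vinylogous 1,3-diketone that enolises at C4a. O-triflation (PhNTf2, Et3N) gives dienyl triflate F17, and palladium-catalysed formate hydrogenolysis (Pd(OAc)2, PPh3, HCO2H, Bu3N) returns to the route at 15. The uncertainty here is whether triflation occurs on the C4 or the C7 oxygen.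

Further compounds
F1 | step 3 | (R)-4-hydroxycyclohex-2-en-1-one | O[C@@H]1CCC(=O)C=C1
F2 | step 3 | (R)-4-[(tert-butyldimethylsilyl)oxy]cyclohex-2-en-1-one | CC(C)(C)[Si](C)(C)O[C@@H]1CCC(=O)C=C1
F3 | step 3 | 3-(tert-butyldimethylsilyloxy)penta-1,3-diene | CC=C(O[Si](C)(C)C(C)(C)C)C=C
F4 | step 3 | cis-octalone: 1-epi, bis-silyl analogue of 8 without bridge (C1 OSi β, C6=C7 silyl enol ether) | CC(C)(C)[Si](C)(C)O[C@@H]1CCC(=O)[C@H]2CC=C(O[Si](C)(C)C(C)(C)C)C(C)[C@H]21
F5 | step 3 | 3-methyl derivative of F4 | CC(C)(C)[Si](C)(C)O[C@@H]1C[C@H](C)C(=O)[C@H]2CC=C(O[Si](C)(C)C(C)(C)C)C(C)[C@H]21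
F6 | step 3 | C4 alcohol of F5 | CC(C)(C)[Si](C)(C)O[C@@H]1C[C@H](C)C(O)[C@H]2CC=C(O[Si](C)(C)C(C)(C)C)C(C)[C@H]21
F7 | step 3 | C4 methanesulfonate of F6 | CC(C)(C)[Si](C)(C)O[C@@H]1C[C@H](C)C(OS(C)(=O)=O)[C@H]2CC=C(O[Si](C)(C)C(C)(C)C)C(C)[C@H]21
F8 | step 3 | tert-butyldimethylsilyl ether of 1-epi-15 | CC(C)(C)[Si](C)(C)O[C@@H]1C[C@H](C)C=C2C=CC(=O)C(C)[C@H]21
F9 | step 3 | 1-epi-15 | O[C@@H]1C[C@H](C)C=C2C=CC(=O)C(C)[C@H]21
F10 | step 3 | 4-nitrobenzoate of 15 | O=C(O[C@H]1C[C@H](C)C=C2C=CC(=O)C(C)[C@H]21)c1ccc(cc1)[N+](=O)[O-]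
F11 | step 14 | triethylsilyl ether of 15 | CC[Si](CC)(CC)O[C@H]1C[C@H](C)C=C2C=CC(=O)C(C)[C@H]21
F12 | step 14 | C8 aldol of F11 with 28 | CC[Si](CC)(CC)O[C@H]1C[C@H](C)C=C2C=CC(=O)[C@](C)(C(O)CCO[Si](C)(C)C(C)(C)C)[C@H]21
F13 | step 14 | C7 methyl carbinol diol from F12 | CC[Si](CC)(CC)O[C@H]1C[C@H](C)C=C2C=C[C@@](C)(O)[C@](C)(C(O)CCO[Si](C)(C)C(C)(C)C)[C@H]21
F14 | step 14 | side-chain ketone from F13 | CC[Si](CC)(CC)O[C@H]1C[C@H](C)C=C2C=C[C@@](C)(O)[C@](C)(C(=O)CCO[Si](C)(C)C(C)(C)C)[C@H]21
F15 | step 14 | C1 alcohol from F14 | O[C@H]1C[C@H](C)C=C2C=C[C@@](C)(O)[C@](C)(C(=O)CCO[Si](C)(C)C(C)(C)C)[C@H]21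
F16 | step 7 | (1S,3S,4aS,8aR)-1-hydroxy-3,8-dimethyl-1,2,3,4a,8,8a-hexahydronaphthalene-4,7-dione | O[C@H]1C[C@H](C)C(=O)[C@H]2C=CC(=O)C(C)[C@H]21
F17 | step 7 | C4 enol trifluoromethanesulfonate of F16 | O[C@H]1C[C@H](C)C(OS(=O)(=O)C(F)(F)F)=C2C=CC(=O)C(C)[C@H]21
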